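**Retrosynthetic overview**

1. 13 ⇐ 10: one base cascade on a 2‑oxabicyclo[2.2.2]octan‑8‑one unveils the enone and the tertiary alcohol: retro‑oxa‑Michael opening of the O2–C1 bond, 1,2‑benzoyl shift from the tertiary oxygen to the freed CH2–O, loss of a formate.
2. 10 ⇐ 9: formyloxy from formyl by Baeyer–Villiger oxidation (retention).
3. 9 ⇐ 7 + 6 by Diels–Alder reaction: the two new C–C bonds close the carbocycle, the only ring built in the route; the bought pyran ring is a temporary bridge and is opened last. All three stereocentres of 13 are set here.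
4. Enabling feature: the C3=C4–C5=C6 diene held s‑cis in the 4‑silyloxy‑2H‑pyran ring of 7. Ring oxygen O1 and the C4 silyloxy group push electron density to C3; the O1–C2H2 unit ends as the CH2O group of 13, and the O1–C6 bond is the leaving group that later gives the enone.
5. 7 ⇐ 2,3‑dihydro‑4H‑pyran‑4‑one 1 + benzoic acid 2; 6 ⇐ malonaldehyde enolate 4 + benzoyl chloride 5.

Key step: step 4

Assumption: the enantiomer of the chromium catalyst is taken to be the one that exposes the Re,Re face of 6. Compounds 1, 2, 4 and 5 are commercial.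

**Route**

Step 1
Reactants: 1 2,3-dihydro-4H-pyran-4-one; 2 benzoic acid (excess)
Product: 3 4-oxo-3,4-dihydro-2H-pyran-3-yl benzoate (racemic)
Conditions: Mn(OAc)3·2H2O (2.5 equiv, trivalent manganese), benzene, reflux, Dean–Stark
Reagents that add atoms: none
Why: α'-Acyloxylation of an enone by trivalent manganese (manganese enolate, α'-keto radical, transfer of a benzoate ligand exchanged in from 2) should take place at C3, the only position of 1 with enolisable hydrogens; the stereocentre is formed racemic, which is harmless because step 3 makes it trigonal.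

Step 2
Reactants: 4 tetrabutylammonium (E)-3-oxoprop-1-en-1-olate (malonaldehyde tetrabutylammonium salt); 5 benzoyl chloride
Product: 6 (E)-3-oxoprop-1-en-1-yl benzoate
Conditions: CH2Cl2, 0 °C
Reagents that add atoms: none
Why: O‑Acylation of the ambident enolate by an acid chloride should give the enol ester (a vinylogous anhydride) with the E geometry of the W‑shaped anion.

Step 3
Reactants: 3 4-oxo-3,4-dihydro-2H-pyran-3-yl benzoate
Product: 7 4-[(triethylsilyl)oxy]-2H-pyran-3-yl benzoate
Conditions: TESOTf (1.2 equiv), Et3N (1.5 equiv), CH2Cl2, −78 °C; pentane, cold filtration, used at once below −40 °C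
Reagents that add atoms: triethylsilyl trifluoromethanesulfonate (TESOTf), CC[Si](CC)(CC)OS(=O)(=O)C(F)(F)F
Why: Soft enolisation (O‑silylation of the vinylogous ester carbonyl, then deprotonation at C3, the only acidic position) should give the cross‑conjugated silyl dienol ether; it is kept cold because a 2H‑pyran can open by 6π electrocyclic ring opening.

Step 4
Reactants: 7 4-[(triethylsilyl)oxy]-2H-pyran-3-yl benzoate; 6 (E)-3-oxoprop-1-en-1-yl benzoate
Product: 9 (1S,4R,5S,6R)-6-formyl-8-oxo-2-oxabicyclo[2.2.2]octane-4,5-diyl dibenzoate, via silyl enol ether cycloadduct 8 (not isolated)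
Conditions: [Cr(salen)]SbF6 (5 mol%, enantiomer giving the (1S,4R,5S,6R) product; salen = N,N'-bis(3,5-di-tert-butylsalicylidene)-trans-cyclohexane-1,2-diaminate; trivalent chromium), 4 Å MS, CH2Cl2, −60 to −30 °C; then AcOH–THF–H2O, 0 °C
Reagents that add atoms: none
Why: Normal‑electron‑demand Diels–Alder reaction ([4+2], concerted but asynchronous, Lewis acid on the formyl oxygen of 6): C3 of 7 bonds to C3 of 6 and C6 of 7 bonds to C2 of 6, which are the bond between the quaternary carbinol carbon and the benzoyloxy‑bearing carbon and the bond between the later alkene CH and the later CH(OH) of 13. The closest known reaction type is the Diels–Alder reaction of 2‑silyloxycyclohexa‑1,3‑dienes and of 1‑heteroatom‑3‑silyloxy dienes with α,β‑unsaturated aldehydes, also in its enantioselective form with cationic salen chromium Lewis acids. The one ring closed is the carbocycle, by intermolecular suprafacial [4+2] addition across the s‑cis diene of the pyran, whose O1–C2H2 unit becomes the third bridge of the 2‑oxabicyclo[2.2.2]octene. Of the four new stereocentres, C5 and C6 keep the trans relation of the (E)‑alkene of 6; their orientation follows the endo rule (formyl under the diene and so syn to the C7=C8 bridge, benzoyloxy syn to the O2–C3 bridge); the bridgeheads C1 and C4 follow from the diene face used; the absolute sense is set by the catalyst, which must deliver the diene to the Re,Re face of 6. The step needs regioselectivity (O1 and the 4‑silyloxy group both make C3 of 7 the nucleophilic terminus, and the enal is β‑polarised), endo selectivity (secondary overlap with the coordinated formyl group) and chemoselectivity for C=C over C=O addition, which the low electrophilicity of the formyl carbon of the vinylogous anhydride 6 should favour. Mild aqueous acid then protonates the silyl enol ether of 8 at C7 and should give ketone 9 without opening the bridge.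

Step 5
Reactants: 9 (1S,4R,5S,6R)-6-formyl-8-oxo-2-oxabicyclo[2.2.2]octane-4,5-diyl dibenzoate
Product: 10 (1S,4R,5S,6R)-6-(formyloxy)-8-oxo-2-oxabicyclo[2.2.2]octane-4,5-diyl dibenzoate
Conditions: mCPBA (1.3 equiv), CH2Cl2, 0 °C to rt
Reagents that add atoms: 3-chloroperoxybenzoic acid (mCPBA), O=C(OO)c1cccc(Cl)c1
Why: Baeyer–Villiger oxidation of an α‑branched aldehyde, in which the secondary ring carbon migrates in the Criegee intermediate with retention, should turn the formyl‑bearing centre into the oxygen‑bearing centre without change of geometry; the aldehyde should react far faster than the hindered, unstrained ring ketone or the benzoates.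

Step 6
Reactants: 10 (1S,4R,5S,6R)-6-(formyloxy)-8-oxo-2-oxabicyclo[2.2.2]octane-4,5-diyl dibenzoate
Product: 13 [(1R,2S,3R)-2-(benzoyloxy)-1,3-dihydroxy-6-oxocyclohex-4-en-1-yl]methyl benzoate, via ring-opened tertiary benzoate 11 (not isolated), via rearranged primary benzoate formate 12 (not isolated)
Conditions: DBU (0.2 equiv), CH2Cl2, −20 to 0 °C; then MeOH, 0 °C; AcOH quench
Reagents that add atoms: none
Why: Base‑catalysed E1cB retro‑oxa‑Michael reaction (deprotonation at C7, the only enolisable position, expels ring oxygen O2 from C1 and gives the enone), then 1,2‑O→O benzoyl migration from the tertiary to the freed primary oxygen through a five‑membered orthoester anion, which removes the alkoxide from the reversible oxa‑Michael equilibrium, then base‑catalysed transesterification of the formate with methanol; no stereocentre is touched.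

**Compound list**

1 | 2,3-dihydro-4H-pyran-4-one | O=C1C=COCC1 | starting material
2 | benzoic acid | O=C(O)c1ccccc1 | starting material
3 | 4-oxo-3,4-dihydro-2H-pyran-3-yl benzoate (racemic) | O=C1C=COCC1OC(=O)c1ccccc1 | intermediate
4 | tetrabutylammonium (E)-3-oxoprop-1-en-1-olate | CCCC[N+](CCCC)(CCCC)CCCC.[O-]/C=C/C=O | starting material
5 | benzoyl chloride | O=C(Cl)c1ccccc1 | starting material
6 | (E)-3-oxoprop-1-en-1-yl benzoate | O=C/C=C/OC(=O)c1ccccc1 | intermediate
7 | 4-[(triethylsilyl)oxy]-2H-pyran-3-yl benzoate | CC[Si](CC)(CC)OC1=C(OC(=O)c2ccccc2)COC=C1 | intermediate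
8 | (1S,4R,5S,6R)-6-formyl-8-[(triethylsilyl)oxy]-2-oxabicyclo[2.2.2]oct-7-ene-4,5-diyl dibenzoate (formyl syn to the C7=C8 bridge, 5-benzoyloxy syn to the O2–C3 bridge) | O=C(c1ccccc1)O[C@@]12CO[C@@H](C=C1O[Si](CC)(CC)CC)[C@@H](C=O)[C@@H]2OC(=O)c1ccccc1 | intermediate (not isolated)
9 | (1S,4R,5S,6R)-6-formyl-8-oxo-2-oxabicyclo[2.2.2]octane-4,5-diyl dibenzoate | O=C(c1ccccc1)O[C@@]12CO[C@@H](CC1=O)[C@@H](C=O)[C@@H]2OC(=O)c1ccccc1 | intermediate
10 | (1S,4R,5S,6R)-6-(formyloxy)-8-oxo-2-oxabicyclo[2.2.2]octane-4,5-diyl dibenzoate | O=C(c1ccccc1)O[C@@]12CO[C@@H](CC1=O)[C@@H](OC=O)[C@@H]2OC(=O)c1ccccc1 | intermediate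
11 | (1R,2S,3R)-3-(formyloxy)-1-(hydroxymethyl)-6-oxocyclohex-4-ene-1,2-diyl dibenzoate | OC[C@]1(OC(=O)c2ccccc2)C(=O)C=C[C@@H](OC=O)[C@@H]1OC(=O)c1ccccc1 | intermediate (not isolated)
12 | [(1R,2S,3R)-2-(benzoyloxy)-3-(formyloxy)-1-hydroxy-6-oxocyclohex-4-en-1-yl]methyl benzoate | O=C(OC[C@]1(O)C(=O)C=C[C@@H](OC=O)[C@@H]1OC(=O)c1ccccc1)c1ccccc1 | intermediate (not isolated)
13 | [(1R,2S,3R)-2-(benzoyloxy)-1,3-dihydroxy-6-oxocyclohex-4-en-1-yl]methyl benzoate | O=C(OC[C@]1(O)C(=O)C=C[C@@H](O)[C@@H]1OC(=O)c1ccccc1)c1ccccc1 | target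

**Count and risks**

Total step count: 6. Longest linear sequence: 5 steps (steps 1, 3, 4, 5, 6); step 2 is a one‑step branch.

Step 4 is the most exposed. The diene may open by 6π electrocyclic ring opening before it is trapped; the Lewis acid may divert the diene to the formyl C=O group (hetero‑Diels–Alder or Mukaiyama aldol addition); facial control by the catalyst may be poor. Fallback (catalyst‑free cycloaddition and resolution): setting out from 7 and 6, the cycloaddition is run without Lewis acid in toluene at −20 to 5 °C. This is the classical thermal mode of 1‑alkoxy‑3‑silyloxy dienes with enals; it keeps the regio‑ and endo‑control and cannot reach the C=O group. It should give 8 together with the enantiomeric silyl enol ether cycloadduct F1. The same acetic acid work‑up gives 9 together with the enantiomeric keto aldehyde F2. Step 5 on the racemate gives 10 and the enantiomeric formate F3, which are separated by preparative chromatography on a chiral stationary phase (amylose tris(3,5‑dimethylphenylcarbamate)). The route is rejoined at 10.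

Step 5 may fail by migration of hydrogen instead of the ring carbon in the Criegee intermediate (over‑oxidation to the carboxylic acid), or by oxidation of the ring ketone as well. Fallback (radical decarboxylative hydroxylation): setting out from 9, Pinnick oxidation (NaClO2, NaH2PO4, 2‑methylbut‑2‑ene, t‑BuOH–H2O) gives the carboxylic acid F4 on purpose. Esterification with N‑hydroxypyridine‑2‑thione (DCC, CH2Cl2, dark) gives the thiohydroxamate ester F5. Its photolysis under O2 with t‑BuSH (Barton decarboxylation with oxygen trapping) should give the hydroperoxide F6, oxygen entering the secondary radical anti to the vicinal benzoate, that is with the geometry of the migration it replaces. P(OMe)3 reduces it to the alcohol F7. DBU (0.2 equiv) in CH2Cl2 as in step 6 then opens the bridge to the ring‑opened diol dibenzoate F8, whose benzoyl shift gives 13, where the route is rejoined.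

Step 6 may fail by wandering of the secondary benzoate to the freed hydroxyl groups under amine base, or by further β‑elimination of the γ‑oxygenated enone towards a phenol. Fallback (silyl‑mediated opening, acid finish): setting out from 10, soft enolisation with TMSOTf/Et3N in CH2Cl2 at −78 °C, the known way to open oxabicyclic β‑alkoxy ketones, gives the ring‑opened enone with the primary oxygen capped at once as the trimethylsilyl ether F9, so that no alkoxide is ever free. Camphorsulfonic acid (cat.) in MeOH at 0 °C then removes the silyl group, lets the tertiary benzoate shift to the primary oxygen under acid catalysis (through 11 and 12) and cleaves the formate by acid‑catalysed transesterification. The route is rejoined at 13.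

**Further compounds**

F1 | step 4 | (1R,4S,5R,6S)-6-formyl-8-[(triethylsilyl)oxy]-2-oxabicyclo[2.2.2]oct-7-ene-4,5-diyl dibenzoate | O=C(c1ccccc1)O[C@]12CO[C@H](C=C1O[Si](CC)(CC)CC)[C@H](C=O)[C@H]2OC(=O)c1ccccc1
F2 | step 4 | (1R,4S,5R,6S)-6-formyl-8-oxo-2-oxabicyclo[2.2.2]octane-4,5-diyl dibenzoate | O=C(c1ccccc1)O[C@]12CO[C@H](CC1=O)[C@H](C=O)[C@H]2OC(=O)c1ccccc1
F3 | step 4 | (1R,4S,5R,6S)-6-(formyloxy)-8-oxo-2-oxabicyclo[2.2.2]octane-4,5-diyl dibenzoate | O=C(c1ccccc1)O[C@]12CO[C@H](CC1=O)[C@H](OC=O)[C@H]2OC(=O)c1ccccc1
F4 | step 5 | (1S,4R,5S,6R)-4,5-bis(benzoyloxy)-8-oxo-2-oxabicyclo[2.2.2]octane-6-carboxylic acid | O=C(c1ccccc1)O[C@@]12CO[C@@H](CC1=O)[C@@H](C(=O)O)[C@@H]2OC(=O)c1ccccc1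
F5 | step 5 | 2-thioxopyridin-1(2H)-yl (1S,4R,5S,6R)-4,5-bis(benzoyloxy)-8-oxo-2-oxabicyclo[2.2.2]octane-6-carboxylate | O=C(c1ccccc1)O[C@@]12CO[C@@H](CC1=O)[C@@H](C(=O)ON1C=CC=CC1=S)[C@@H]2OC(=O)c1ccccc1
F6 | step 5 | (1S,4R,5S,6R)-6-hydroperoxy-8-oxo-2-oxabicyclo[2.2.2]octane-4,5-diyl dibenzoate | O=C(c1ccccc1)O[C@@]12CO[C@@H](CC1=O)[C@@H](OO)[C@@H]2OC(=O)c1ccccc1
F7 | step 5 | (1S,4R,5S,6R)-6-hydroxy-8-oxo-2-oxabicyclo[2.2.2]octane-4,5-diyl dibenzoate | O=C(c1ccccc1)O[C@@]12CO[C@@H](CC1=O)[C@@H](O)[C@@H]2OC(=O)c1ccccc1
F8 | step 5 | (1R,2S,3R)-3-hydroxy-1-(hydroxymethyl)-6-oxocyclohex-4-ene-1,2-diyl dibenzoate | OC[C@]1(OC(=O)c2ccccc2)C(=O)C=C[C@@H](O)[C@@H]1OC(=O)c1ccccc1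
F9 | step 6 | (1R,2S,3R)-3-(formyloxy)-6-oxo-1-{[(trimethylsilyl)oxy]methyl}cyclohex-4-ene-1,2-diyl dibenzoate | C[Si](C)(C)OC[C@]1(OC(=O)c2ccccc2)C(=O)C=C[C@@H](OC=O)[C@@H]1OC(=O)c1ccccc1
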